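**Plan**

- Retrosynthetic cuts, in order (flavanone numbering throughout): the aryl ether bond O1–C8a of ring C; the C2–O bond, back to the C2=C3 alkene of a chalcone; the C2=C3 bond (aldol condensation); the acetyl–ring A bond and the prenyl–ring B bond.
- Forward order: ring B aldehyde by Stille prenylation; ring A ketone by acylation of 5-fluororesorcinol and MOM protection; chain joined by Claisen–Schmidt condensation; C2–O installed; ring C (the only ring made) closed; MOM groups removed.
- Enabling feature: the C4 carbonyl sits on C4a, ortho to C8a of ring A. With fluorine on C8a, the unit F–C8a=C4a–C4=O is a vinylogous acyl fluoride, and the oxygen on C2 reaches C8a through a six-membered transition state.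
- Helpers: the fluorine (activator and leaving group, lost in the key step) and two MOM ethers that keep ring A from becoming a deactivating phenoxide (removed last).
- Stereochemistry: the single centre C2 (S) comes from ligand-controlled copper-catalysed β-borylation of the chalcone and C–B to C–O oxidation with retention; the ring closure breaks no bond at C2.

Key step: step 6

Assumption: the (R,Sp)-Josiphos–copper boryl is taken to deliver boron to the chalcone face that gives the (S)-boronate; should a first run give the (R)-series, the mirror-image ligand is used with nothing else changed.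

**Step 1**
Reactants: 1 3-bromo-4-methoxybenzaldehyde; 2 tributyl(3-methylbut-2-en-1-yl)stannane
Product: 3 4-methoxy-3-(3-methylbut-2-en-1-yl)benzaldehyde
Conditions: Pd(PPh3)4 (5 mol %), DMF, 95 °C
Reagents that add atoms: none
Why: Stille coupling, in which zerovalent palladium inserts into the C–Br bond, the allylic stannane transmetalates and reductive elimination at the unsubstituted allyl terminus should give the linear prenyl arene, the aldehyde being inert to the stannane in the absence of a Lewis acid.

**Step 2**
Reactants: 4 5-fluorobenzene-1,3-diol (5-fluororesorcinol)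
Product: 5 1-(2-fluoro-4,6-dihydroxyphenyl)ethan-1-one
Conditions: AcOH (1.2 equiv), BF3·OEt2 (as medium), 90 °C; aq. NaOAc
Reagents that add atoms: acetic acid CC(=O)O
Why: Friedel–Crafts (Nencki-type) acylation of a resorcinol goes para to one hydroxyl and ortho to the other, which in 4 is the carbon between OH and F (the site also expected for Pechmann condensation of this diol), and the hydrogen-bonded ortho-hydroxy ketone formed is too deactivated for a second acylation.

**Step 3**
Reactants: 5 1-(2-fluoro-4,6-dihydroxyphenyl)ethan-1-one
Product: 6 1-[2-fluoro-4,6-bis(methoxymethoxy)phenyl]ethan-1-one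
Conditions: NaH (2.3 equiv), MOMCl (2.5 equiv), DMF, 0 °C to rt
Reagents that add atoms: chloromethyl methyl ether COCCl
Why: Williamson-type O-alkylation of both phenoxides, with NaH chosen because the hydrogen-bonded ortho-hydroxyl resists alkylation under amine-base conditions, gives acetal ethers that should survive hydroxide, the copper boryl, perborate and the amide base used later.

**Step 4**
Reactants: 6 1-[2-fluoro-4,6-bis(methoxymethoxy)phenyl]ethan-1-one; 3 4-methoxy-3-(3-methylbut-2-en-1-yl)benzaldehyde
Product: 7 (2E)-1-[2-fluoro-4,6-bis(methoxymethoxy)phenyl]-3-[4-methoxy-3-(3-methylbut-2-en-1-yl)phenyl]prop-2-en-1-one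
Conditions: KOH (50 % aq.), EtOH, 0 °C to rt
Reagents that add atoms: none
Why: Claisen–Schmidt condensation, in which the ketone enolate adds to the non-enolisable aldehyde and E1cB loss of water gives the thermodynamically favoured (E)-enone, while intermolecular displacement of the fluorine by hydroxide or ethoxide should be slow in the protic medium at room temperature.

**Step 5**
Reactants: 7 (2E)-1-[2-fluoro-4,6-bis(methoxymethoxy)phenyl]-3-[4-methoxy-3-(3-methylbut-2-en-1-yl)phenyl]prop-2-en-1-one
Product: 9 (3S)-1-[2-fluoro-4,6-bis(methoxymethoxy)phenyl]-3-hydroxy-3-[4-methoxy-3-(3-methylbut-2-en-1-yl)phenyl]propan-1-one, via pinacol boronate 8 (not isolated)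
Conditions: CuCl (5 mol %), NaOt-Bu (8 mol %), (R)-1-[(Sp)-2-(diphenylphosphino)ferrocenyl]ethyldicyclohexylphosphine (Josiphos, 5 mol %), B2pin2 (1.1 equiv), MeOH (2 equiv), THF, rt; then NaBO3·4H2O, THF/H2O, rt
Reagents that add atoms: bis(pinacolato)diboron CC1(C)OB(OC1(C)C)B1OC(C)(C)C(C)(C)O1 (boron of 8); sodium perborate [Na+].[Na+].O[B-]1(O)OO[B-](O)(O)OO1 (oxygen of 9)
Why: Copper-catalysed enantioselective conjugate borylation of an enone (chalcones are standard substrates) places boron on the β-carbon on the face chosen by the chiral diphosphine, methanol protonates the copper enolate, and perborate converts C–B into C–O by a 1,2-shift with retention, so the (S)-boronate should give the (S)-carbinol while the isolated prenyl alkene and the aryl fluoride stay untouched.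

**Step 6**
Reactants: 9 (3S)-1-[2-fluoro-4,6-bis(methoxymethoxy)phenyl]-3-hydroxy-3-[4-methoxy-3-(3-methylbut-2-en-1-yl)phenyl]propan-1-one
Product: 11 (2S)-2-[4-methoxy-3-(3-methylbut-2-en-1-yl)phenyl]-5,7-bis(methoxymethoxy)-2,3-dihydro-4H-chromen-4-one, via sodium alkoxide 10 (not isolated)
Conditions: NaN(SiMe3)2 (1.05 equiv), THF (0.02 M), −78 to 0 °C; pH 7 buffer
Reagents that add atoms: none
Why: NaN(SiMe3)2 removes the carbinol proton and the sodium alkoxide 10 adds to C8a, the fluorine-bearing carbon ortho to the C4 carbonyl, to give a Meisenheimer adduct whose charge rests on the carbonyl oxygen, and loss of fluoride restores ring A. The closest known reaction type is the intramolecular SNAr etherification of ortho-fluoroaryl ketones by a tethered alkoxide, the oxygen counterpart of the quinolone-forming cyclisation of ortho-fluorobenzoyl enamines. Ring C closes as a six-membered ring by addition–elimination at an sp2 carbon, formally 6-endo-trig with respect to the C4a=C8a bond of the vinylogous acyl fluoride F–C8a=C4a–C4=O. No stereocentre is created: the O1–C8a bond forms away from C2, none of whose four bonds is broken, so the (S) configuration set in step 5 should be carried through, which a reversible oxa-Michael closure at C2 could not guarantee. The step needs attack at C8a and not at the MOM-bearing ortho carbon (fluoride is the only competent leaving group and the strongest activator of addition), and it needs arylation to outrun retro-aldol cleavage, loss of water to the chalcone and base-induced opening of the product; one equivalent of a non-nucleophilic amide base, the sodium counter-ion, low temperature, high dilution and the six-membered transition state are chosen to secure this.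

**Step 7**
Reactants: 11 (2S)-2-[4-methoxy-3-(3-methylbut-2-en-1-yl)phenyl]-5,7-bis(methoxymethoxy)-2,3-dihydro-4H-chromen-4-one
Product: 12 (2S)-5,7-dihydroxy-2-[4-methoxy-3-(3-methylbut-2-en-1-yl)phenyl]-2,3-dihydro-4H-chromen-4-one (4'-O-methyllicoflavanone)
Conditions: 3 M HCl (aq), MeOH/THF, 40 °C
Reagents that add atoms: none
Why: Acid-catalysed acetal cleavage with transfer of the methylene unit to methanol frees both phenols (the 5-ether assisted by the neighbouring carbonyl), the prenyl group has no ortho hydroxyl with which to cyclise, and C2, which epimerises through base-mediated ring opening, should hold under dilute acid at mild temperature.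

**Compound list**

1 | 3-bromo-4-methoxybenzaldehyde | COc1ccc(C=O)cc1Br | starting material
2 | tributyl(3-methylbut-2-en-1-yl)stannane | CCCC[Sn](CCCC)(CCCC)CC=C(C)C | starting material
3 | 4-methoxy-3-(3-methylbut-2-en-1-yl)benzaldehyde | COc1ccc(C=O)cc1CC=C(C)C | intermediate
4 | 5-fluorobenzene-1,3-diol (5-fluororesorcinol) | Oc1cc(O)cc(F)c1 | starting material
5 | 1-(2-fluoro-4,6-dihydroxyphenyl)ethan-1-one | CC(=O)c1c(O)cc(O)cc1F | intermediate
6 | 1-[2-fluoro-4,6-bis(methoxymethoxy)phenyl]ethan-1-one | CC(=O)c1c(OCOC)cc(OCOC)cc1F | intermediate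
7 | (2E)-1-[2-fluoro-4,6-bis(methoxymethoxy)phenyl]-3-[4-methoxy-3-(3-methylbut-2-en-1-yl)phenyl]prop-2-en-1-one | COc1ccc(/C=C/C(=O)c2c(OCOC)cc(OCOC)cc2F)cc1CC=C(C)C | intermediate
8 | (3S)-1-[2-fluoro-4,6-bis(methoxymethoxy)phenyl]-3-[4-methoxy-3-(3-methylbut-2-en-1-yl)phenyl]-3-(4,4,5,5-tetramethyl-1,3,2-dioxaborolan-2-yl)propan-1-one (not isolated) | COc1ccc([C@H](CC(=O)c2c(OCOC)cc(OCOC)cc2F)B2OC(C)(C)C(C)(C)O2)cc1CC=C(C)C | intermediate
9 | (3S)-1-[2-fluoro-4,6-bis(methoxymethoxy)phenyl]-3-hydroxy-3-[4-methoxy-3-(3-methylbut-2-en-1-yl)phenyl]propan-1-one | COc1ccc([C@H](CC(=O)c2c(OCOC)cc(OCOC)cc2F)O)cc1CC=C(C)C | intermediate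
10 | sodium (1S)-3-[2-fluoro-4,6-bis(methoxymethoxy)phenyl]-1-[4-methoxy-3-(3-methylbut-2-en-1-yl)phenyl]-3-oxopropan-1-olate (not isolated) | COc1ccc([C@H](CC(=O)c2c(OCOC)cc(OCOC)cc2F)[O-])cc1CC=C(C)C.[Na+] | intermediate
11 | (2S)-2-[4-methoxy-3-(3-methylbut-2-en-1-yl)phenyl]-5,7-bis(methoxymethoxy)-2,3-dihydro-4H-chromen-4-one | COc1ccc([C@@H]2CC(=O)c3c(OCOC)cc(OCOC)cc3O2)cc1CC=C(C)C | intermediate
12 | (2S)-5,7-dihydroxy-2-[4-methoxy-3-(3-methylbut-2-en-1-yl)phenyl]-2,3-dihydro-4H-chromen-4-one (4'-O-methyllicoflavanone) | COc1ccc([C@@H]2CC(=O)c3c(O)cc(O)cc3O2)cc1CC=C(C)C | target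

**Totals**

Total steps: 7. Longest linear sequence: 6 (steps 2 to 7, from 5-fluororesorcinol 4).

**Steps most likely to fail**

Step 6. The alkoxide may undergo retro-aldol cleavage and re-addition (erosion of configuration) or β-elimination of water, and the product ring may be opened by residual base. Fallback: setting out from aldol 9, the ketone is reduced with NaBH4 (MeOH, 0 °C) to (1RS,3S)-1-[2-fluoro-4,6-bis(methoxymethoxy)phenyl]-3-[4-methoxy-3-(3-methylbut-2-en-1-yl)phenyl]propane-1,3-diol F1, in which neither retro-aldol cleavage nor β-elimination is possible. KOt-Bu in THF at 65 °C should then close the ether by SNAr at the non-activated fluoroarene, whose two meta alkoxy groups are mildly activating by induction; only the C3 alkoxide can reach the C–F carbon through a six-membered transition state. This gives (2S,4RS)-2-[4-methoxy-3-(3-methylbut-2-en-1-yl)phenyl]-5,7-bis(methoxymethoxy)-3,4-dihydro-2H-chromen-4-ol F2, and Dess–Martin periodinane (NaHCO3, CH2Cl2) oxidises the C4 carbinol to rejoin the route at 11.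

Step 5. Facial selectivity of boryl transfer may be poor or reversed on an enone whose ring A is twisted out of conjugation, and partial retro-aldol may occur in the basic oxidative work-up. Fallback: setting out from chalcone 7, Juliá–Colonna epoxidation (poly-D-leucine, urea–H2O2, DBU, THF, rt) attacks only the electron-poor alkene. Poly-D-leucine is chosen as the antipode of the poly-L-leucine that gives (2R,3S)-epoxy ketones. The product should be [(2S,3R)-3-[4-methoxy-3-(3-methylbut-2-en-1-yl)phenyl]oxiran-2-yl][2-fluoro-4,6-bis(methoxymethoxy)phenyl]methanone F3. SmI2 (THF/MeOH, −90 °C) then cleaves the Cα–O bond of the α,β-epoxy ketone through the ketyl, leaving the benzylic C–O bond and its configuration intact, and returns to the route at 9.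

Step 1. Allyl transposition during transmetalation and reductive elimination may give the 1,1-dimethylallyl isomer, and oxidative addition ortho to the methoxy group may be sluggish. Fallback: setting out from bromide 1, the aldehyde is masked with ethylene glycol (p-TsOH, toluene, reflux with water removal) as 2-(3-bromo-4-methoxyphenyl)-1,3-dioxolane F4. Bromine–lithium exchange (n-BuLi, THF, −78 °C), transmetalation with CuBr·SMe2 and SN2 alkylation with 1-bromo-3-methylbut-2-ene should give 2-[4-methoxy-3-(3-methylbut-2-en-1-yl)phenyl]-1,3-dioxolane F5, and dilute aqueous HCl in THF returns aldehyde 3.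

**Further compounds**

F1 | step 6 | (1RS,3S)-1-[2-fluoro-4,6-bis(methoxymethoxy)phenyl]-3-[4-methoxy-3-(3-methylbut-2-en-1-yl)phenyl]propane-1,3-diol | COc1ccc([C@H](CC(O)c2c(OCOC)cc(OCOC)cc2F)O)cc1CC=C(C)C
F2 | step 6 | (2S,4RS)-2-[4-methoxy-3-(3-methylbut-2-en-1-yl)phenyl]-5,7-bis(methoxymethoxy)-3,4-dihydro-2H-chromen-4-ol | COc1ccc([C@@H]2CC(O)c3c(OCOC)cc(OCOC)cc3O2)cc1CC=C(C)C
F3 | step 5 | [(2S,3R)-3-[4-methoxy-3-(3-methylbut-2-en-1-yl)phenyl]oxiran-2-yl][2-fluoro-4,6-bis(methoxymethoxy)phenyl]methanone | COc1ccc([C@@H]2[C@@H](C(=O)c3c(OCOC)cc(OCOC)cc3F)O2)cc1CC=C(C)C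
F4 | step 1 | 2-(3-bromo-4-methoxyphenyl)-1,3-dioxolane | COc1ccc(C2OCCO2)cc1Br
F5 | step 1 | 2-[4-methoxy-3-(3-methylbut-2-en-1-yl)phenyl]-1,3-dioxolane | COc1ccc(C2OCCO2)cc1CC=C(C)C
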